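**Plan**

- Retrosynthesis: the 4'-O–MOM bond is cut first, then C4a–C5 of ring A. This leaves a (2S)-2-aryl-2,3-dihydro-4H-pyran-4-one (rings B and C) carrying a C8–C7–C6–C5 β-keto ester arm on C8a.
- Enabling feature: ring A (C4a, C5, C6, C7, C8, C8a) bears oxygen on C5, C7 and C8a, the pattern of a folded triketide. The C8a oxygen is already the ring oxygen O1, so ring A can be grown last by an intramolecular Claisen condensation.
- Further cuts: O1–C8a (cyclodehydration), C4–C4a (acylation of a keto-dioxinone dianion, the dioxinone being the masked β-keto ester), C2–C3 (crossed Claisen), C1'–C2 and C3'–geranyl (aryllithium chemistry on 2,4-dibromophenol). The arm is brought in with the dioxinone because a 6-methyl-dihydropyranone would be deprotonated at C3, not at the methyl group.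
- Forward order: ring B is substituted first, the C2–C4 unit and then the polyketide arm are attached, ring C closes, ring A closes last.
- Stereochemistry: C2 is set by Ru-catalysed asymmetric transfer hydrogenation of the aryl β-keto amide ((S,S)-TsDPEN ligand); its C–O bond is never broken afterwards.

Key step: step 10

Remark: flavanone numbering (O1, C2, C3, C4, C4a, C5–C8, C8a, primed positions for ring B) is used for all intermediates. "Geranyl" is (2E)-3,7-dimethylocta-2,6-dien-1-yl and "Ar" is 3-geranyl-4-(methoxymethoxy)phenyl.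

**Route**

Step 1
Reactants: 1 2,4-dibromophenol
Product: 2 2,4-dibromo-1-(methoxymethoxy)benzene
Conditions: MOMCl, K2CO3, acetone, rt
Reagents that add atoms: chloromethyl methyl ether, COCCl
Why: Williamson-type O-alkylation of the phenoxide with the reactive α-chloro ether installs an acetal that tolerates organolithium and amide bases and later directs the ortho bromine–lithium exchange.

Step 2
Reactants: 2 2,4-dibromo-1-(methoxymethoxy)benzene; 3 geranyl bromide
Product: 5 4-bromo-2-geranyl-1-(methoxymethoxy)benzene, via aryllithium 4 (not isolated)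
Conditions: n-BuLi (1.05 equiv), Et2O, −78 °C; CuBr·SMe2 (0.2 equiv), THF; 3, −78 to 0 °C
Reagents that add atoms: none
Why: Bromine–lithium exchange should occur at the bromine ortho to the chelating OMOM group (faster exchange and the more stable aryllithium), and copper-catalysed SN2 allylic substitution on the primary allylic bromide then joins C3' to the geranyl chain without touching the E alkene.

Step 3
Reactants: 5 4-bromo-2-geranyl-1-(methoxymethoxy)benzene
Product: 7 methyl 3-geranyl-4-(methoxymethoxy)benzoate, via aryllithium 6 (not isolated)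
Conditions: n-BuLi (1.05 equiv), THF, −78 °C; cannulated into ClCO2Me (3 equiv), THF, −78 °C
Reagents that add atoms: methyl chloroformate, COC(=O)Cl
Why: A second bromine–lithium exchange followed by inverse addition to excess chloroformate (acylation of an aryllithium) should give the benzoate without double addition.

Step 4
Reactants: 7 methyl 3-geranyl-4-(methoxymethoxy)benzoate; 8 N-methoxy-N-methylacetamide
Product: 10 3-Ar-N-methoxy-N-methyl-3-oxopropanamide, via lithium enolate 9 (not isolated)
Conditions: 8 (2.5 equiv), LiN(iPr)2 (2.5 equiv), THF, −78 °C; 7, −78 to −10 °C; 1 M HCl to pH 5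
Reagents that add atoms: none
Why: Crossed Claisen condensation of the non-enolisable benzoate with the preformed amide enolate forms C2–C3, the excess enolate deprotonating the β-keto amide and so driving the equilibrium.

Step 5
Reactants: 10 3-Ar-N-methoxy-N-methyl-3-oxopropanamide
Product: 11 (3S)-3-Ar-3-hydroxy-N-methoxy-N-methylpropanamide
Conditions: RuCl[(S,S)-TsDPEN](p-cymene) (1 mol %), HCO2H/Et3N (5:2), CH2Cl2, 30 °C
Reagents that add atoms: none
Why: Noyori–Ikariya asymmetric transfer hydrogenation should reduce only the aryl ketone, the (S,S)-TsDPEN ligand delivering hydride to the Re face (aryl group held by the CH–π contact with the cymene ligand, as for acetophenone), which sets C2 as S while the amide, the MOM acetal and the trisubstituted alkenes stay inert.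

Step 6
Reactants: 12 2,2,6-trimethyl-4H-1,3-dioxin-4-one
Product: 14 2,2-dimethyl-6-(2-oxopropyl)-4H-1,3-dioxin-4-one, via lithium dienolate 13 (not isolated)
Conditions: 12 (2 equiv), LiN(SiMe3)2 (2 equiv), THF, −78 °C; AcCl (1 equiv), −78 to −20 °C; 1 M HCl
Reagents that add atoms: acetyl chloride, CC(=O)Cl
Why: γ-Deprotonation gives the vinylogous dienolate, which is C-acylated at the exocyclic carbon by acetyl chloride (vinylogous Claisen-type acylation), half of the dienolate serving as base for the more acidic product.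

Step 7
Reactants: 11 (3S)-3-Ar-3-hydroxy-N-methoxy-N-methylpropanamide; 14 2,2-dimethyl-6-(2-oxopropyl)-4H-1,3-dioxin-4-one
Product: 16 6-[(6S)-6-Ar-6-hydroxy-2,4-dioxohexyl]-2,2-dimethyl-4H-1,3-dioxin-4-one, via dilithium dianion 15 (not isolated)
Conditions: 14 (3.5 equiv), LiN(iPr)2 (7 equiv), THF, −78 to −40 °C; 11, −78 to −30 °C; 1 M HCl to pH 5
Reagents that add atoms: none
Why: Claisen-type C-acylation of a 1,3-dicarbonyl dianion at its terminal, most basic carbon by a Weinreb amide (whose chelated tetrahedral adduct prevents over-addition) forms C4–C4a; the first equivalent of dianion turns the carbinol into a lithium alkoxide that cannot β-eliminate, and C2 is not touched.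

Step 8
Reactants: 16 6-[(6S)-6-Ar-6-hydroxy-2,4-dioxohexyl]-2,2-dimethyl-4H-1,3-dioxin-4-one
Product: 18 6-{[(2S)-2-Ar-4-oxo-3,4-dihydro-2H-pyran-6-yl]methyl}-2,2-dimethyl-4H-1,3-dioxin-4-one, via hemiketal 17 (not isolated)
Conditions: CF3CO2H (10 mol %), 4 Å MS, CH2Cl2, 0 °C to rt
Reagents that add atoms: none
Why: Acid-catalysed cyclodehydration of a δ-hydroxy-β-diketone, in which the C2 hydroxyl adds to the C8a carbonyl and the six-membered hemiketal loses water into conjugation with the C4 ketone, should close ring C with the C2–O bond intact (retention), and once ring C exists the dioxinone arm is trans to C4 across C8a=C4a, which rules out aldol aromatisation.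

Step 9
Reactants: 18 6-{[(2S)-2-Ar-4-oxo-3,4-dihydro-2H-pyran-6-yl]methyl}-2,2-dimethyl-4H-1,3-dioxin-4-one
Product: 20 methyl 4-[(2S)-2-Ar-4-oxo-3,4-dihydro-2H-pyran-6-yl]-3-oxobutanoate, via acylketene 19 (not isolated)
Conditions: MeOH (10 equiv), toluene, 110 °C, sealed tube
Reagents that add atoms: methanol, CO
Why: Thermal retro-hetero-Diels–Alder fragmentation of the dioxinone releases acetone and an acylketene, which excess methanol traps as the methyl β-keto ester under neutral conditions that leave ring C and C2 untouched.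

Step 10
Reactants: 20 methyl 4-[(2S)-2-Ar-4-oxo-3,4-dihydro-2H-pyran-6-yl]-3-oxobutanoate
Product: 22 (2S)-3'-geranyl-5,7-dihydroxy-4'-(methoxymethoxy)flavanone, via trione tautomer 21 (not isolated)
Conditions: Mg(OMe)2 (3 equiv), MeOH, 0 to 40 °C; 1 M HCl, 0 °C, to pH 4
Reagents that add atoms: none
Why: Proposed new method: Mg(OMe)2 should enolise the arm through the C8 methylene to a magnesium dienolate whose charge runs through C8a=C4a to the C4 carbonyl, the vinylogous α-carbon C4a adds to the magnesium-bound ester carbonyl C5, methoxide leaves and the 4a-H trione 21 enolises to the aromatic 5,7-diol. This Claisen closure has not been shown on a 2,3-dihydro-4H-pyran-4-one, and the closest known reaction is the base- or Mg(OMe)2-mediated Claisen cyclisation of 3,5,7-triketo esters to acylphloroglucinols. Ring A closes in a 6-(enolendo)-exo-trig mode, the C8a=C4a bond of the dienolate lying inside the new ring. No stereocentre is formed, and C2 is one carbon removed from any bond that changes. The step needs C-acylation at C4a in preference to lactone or aldol closure and to C3 deprotonation: O1 ties up the C8a enol oxygen so no pyrone can form, the arm is trans to C4 across C8a=C4a so no aldol onto C4 is possible, and the far more acidic C6 and C8 methylenes are deprotonated long before C3, which keeps retro-oxa-Michael opening (the only path to racemisation) slow with this weakly basic, chelating counter-ion. Aromatisation should make the closure irreversible, and the 4'-MOM ether blocks the quinone-methide route by which a free 4'-phenoxide would open ring C.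

Step 11
Reactants: 22 (2S)-3'-geranyl-5,7-dihydroxy-4'-(methoxymethoxy)flavanone
Product: 23 (2S)-3'-geranyl-4',5,7-trihydroxyflavanone (CNP0226020.2)
Conditions: 3 M HCl (aq), MeOH, 40 °C
Reagents that add atoms: none
Why: Acid-catalysed acetal exchange with methanol should cleave the aryl MOM ether under conditions too mild to open the flavanone ring or to protonate the geranyl alkenes, so C2 and the side chain survive.

**Compound list**

1 | 2,4-dibromophenol | Oc1ccc(Br)cc1Br | starting material
2 | 2,4-dibromo-1-(methoxymethoxy)benzene | COCOc1ccc(Br)cc1Br | intermediate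
3 | geranyl bromide, (2E)-1-bromo-3,7-dimethylocta-2,6-diene | CC(C)=CCC/C(C)=C/CBr | starting material
4 | [5-bromo-2-(methoxymethoxy)phenyl]lithium (formed in the flask) | [Li]c1cc(Br)ccc1OCOC | intermediate
5 | 4-bromo-2-geranyl-1-(methoxymethoxy)benzene | CC(C)=CCC/C(C)=C/Cc1cc(Br)ccc1OCOC | intermediate
6 | [3-geranyl-4-(methoxymethoxy)phenyl]lithium (formed in the flask) | CC(C)=CCC/C(C)=C/Cc1cc([Li])ccc1OCOC | intermediate
7 | methyl 3-geranyl-4-(methoxymethoxy)benzoate | CC(C)=CCC/C(C)=C/Cc1cc(C(=O)OC)ccc1OCOC | intermediate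
8 | N-methoxy-N-methylacetamide | CC(=O)N(C)OC | starting material
9 | lithium enolate of N-methoxy-N-methylacetamide (formed in the flask) | C=C(O[Li])N(C)OC | intermediate
10 | 3-[3-geranyl-4-(methoxymethoxy)phenyl]-N-methoxy-N-methyl-3-oxopropanamide | CC(C)=CCC/C(C)=C/Cc1cc(C(=O)CC(=O)N(C)OC)ccc1OCOC | intermediate
11 | (3S)-3-[3-geranyl-4-(methoxymethoxy)phenyl]-3-hydroxy-N-methoxy-N-methylpropanamide | CC(C)=CCC/C(C)=C/Cc1cc([C@@H](O)CC(=O)N(C)OC)ccc1OCOC | intermediate
12 | 2,2,6-trimethyl-4H-1,3-dioxin-4-one | CC1=CC(=O)OC(C)(C)O1 | starting material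
13 | lithium 2,2-dimethyl-6-methylidene-6H-1,3-dioxin-4-olate (formed in the flask) | C=C1C=C(O[Li])OC(C)(C)O1 | intermediate
14 | 2,2-dimethyl-6-(2-oxopropyl)-4H-1,3-dioxin-4-one | CC(=O)CC1=CC(=O)OC(C)(C)O1 | intermediate
15 | dilithium dianion of 14, bis-enolate metalated at the terminal methyl (formed in the flask) | C=C(O[Li])C=C1C=C(O[Li])OC(C)(C)O1 | intermediate
16 | 6-{(6S)-6-[3-geranyl-4-(methoxymethoxy)phenyl]-6-hydroxy-2,4-dioxohexyl}-2,2-dimethyl-4H-1,3-dioxin-4-one | CC(C)=CCC/C(C)=C/Cc1cc([C@@H](O)CC(=O)CC(=O)CC2=CC(=O)OC(C)(C)O2)ccc1OCOC | intermediate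
17 | cyclic hemiketal of 16, 6-{[(6S)-6-Ar-2-hydroxy-4-oxotetrahydro-2H-pyran-2-yl]methyl}-2,2-dimethyl-4H-1,3-dioxin-4-one, hemiketal carbon unassigned (formed in the flask) | CC(C)=CCC/C(C)=C/Cc1cc([C@@H]2CC(=O)CC(O)(CC3=CC(=O)OC(C)(C)O3)O2)ccc1OCOC | intermediate
18 | 6-({(2S)-2-[3-geranyl-4-(methoxymethoxy)phenyl]-4-oxo-3,4-dihydro-2H-pyran-6-yl}methyl)-2,2-dimethyl-4H-1,3-dioxin-4-one | CC(C)=CCC/C(C)=C/Cc1cc([C@@H]2CC(=O)C=C(CC3=CC(=O)OC(C)(C)O3)O2)ccc1OCOC | intermediate
19 | acylketene 4-[(2S)-2-Ar-4-oxo-3,4-dihydro-2H-pyran-6-yl]-3-oxobut-1-en-1-one (formed in the flask) | CC(C)=CCC/C(C)=C/Cc1cc([C@@H]2CC(=O)C=C(CC(=O)C=C=O)O2)ccc1OCOC | intermediate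
20 | methyl 4-{(2S)-2-[3-geranyl-4-(methoxymethoxy)phenyl]-4-oxo-3,4-dihydro-2H-pyran-6-yl}-3-oxobutanoate | CC(C)=CCC/C(C)=C/Cc1cc([C@@H]2CC(=O)C=C(CC(=O)CC(=O)OC)O2)ccc1OCOC | intermediate
21 | (2S)-2-Ar-4a,6-dihydro-2H-chromene-4,5,7(3H)-trione, non-aromatic Claisen adduct, C4a unassigned (formed in the flask) | CC(C)=CCC/C(C)=C/Cc1cc([C@@H]2CC(=O)C3C(=O)CC(=O)C=C3O2)ccc1OCOC | intermediate
22 | (2S)-3'-geranyl-5,7-dihydroxy-4'-(methoxymethoxy)flavanone | CC(C)=CCC/C(C)=C/Cc1cc([C@@H]2CC(=O)c3c(O)cc(O)cc3O2)ccc1OCOC | intermediate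
23 | (2S)-2-{3-[(2E)-3,7-dimethylocta-2,6-dien-1-yl]-4-hydroxyphenyl}-5,7-dihydroxy-2,3-dihydro-4H-chromen-4-one (CNP0226020.2) | CC(C)=CCC/C(C)=C/Cc1cc([C@@H]2CC(=O)c3c(O)cc(O)cc3O2)ccc1O | target

**Step count and risks**

Total: 11 steps. Longest linear sequence: 10 steps (1–5 and 7–11); step 6 is a one-step side branch.

Step 10 is the riskiest. The stabilised dienolate may attack the chelated, partly enolised ester too slowly, so the closure stalls, and long exposure to base may open ring C by retro-oxa-Michael reaction and erode the configuration at C2. The fallback uses known chemistry, sets out from 5 and returns at 23. Bromide 5 would be taken through bromine–lithium exchange (n-BuLi), B(OiPr)3 and mild hydrolysis to [3-geranyl-4-(methoxymethoxy)phenyl]boronic acid F1. Commercial 5,7-dihydroxy-4H-chromen-4-one would be protected (NaH, MOMCl, DMF) as 5,7-bis(methoxymethoxy)-4H-chromen-4-one F2. Enantioselective conjugate addition of F1 to F2 (Pd(OCOCF3)2, the t-BuPyOx antipode that gives 2S, NH4PF6, H2O, ClCH2CH2Cl, 60 °C) would give (2S)-3'-geranyl-4',5,7-tris(methoxymethoxy)flavanone F3. HCl in MeOH as in step 11 would then give 23.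

Step 7 is next. Proton transfer from the carbinol and the active methylenes may quench the dianion, or the lithium aldolate may fragment by retro-aldol reaction, leaving low conversion. The fallback sets out from 11 and returns at 18. Silylation (Et3SiCl, imidazole, CH2Cl2) would give (3S)-3-Ar-N-methoxy-N-methyl-3-(triethylsilyloxy)propanamide F4. This neutral amide would be acylated with about 2.2 equiv of dianion 15 at −78 °C to give 6-[(6S)-6-Ar-2,4-dioxo-6-(triethylsilyloxy)hexyl]-2,2-dimethyl-4H-1,3-dioxin-4-one F5. Wet CF3CO2H in CH2Cl2 would remove the silyl group and cyclodehydrate in one operation to give 18.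

Step 4 is third. The Weinreb acetamide enolate may decompose before it adds to the electron-rich benzoate, so the condensation stays incomplete. The fallback sets out from 5, returns at 11 and bypasses steps 3–5. Bromine–lithium exchange (n-BuLi) and DMF would give 3-geranyl-4-(methoxymethoxy)benzaldehyde F6. An enantioselective Mukaiyama acetate aldol with 1-(tert-butylthio)-1-(trimethylsilyloxy)ethene (Ti(OiPr)4 with the BINOL antipode that gives the S carbinol, then 1 M HCl) would give S-tert-butyl (3S)-3-Ar-3-hydroxypropanethioate F7. Aminolysis with MeNH(OMe)·HCl and i-PrMgCl in THF at −20 °C would give 11.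

**Further compounds**

F1 | step 10 | [3-geranyl-4-(methoxymethoxy)phenyl]boronic acid | CC(C)=CCC/C(C)=C/Cc1cc(B(O)O)ccc1OCOC
F2 | step 10 | 5,7-bis(methoxymethoxy)-4H-chromen-4-one | COCOc1cc(OCOC)c2c(c1)occc2=O
F3 | step 10 | (2S)-3'-geranyl-4',5,7-tris(methoxymethoxy)flavanone | CC(C)=CCC/C(C)=C/Cc1cc([C@@H]2CC(=O)c3c(OCOC)cc(OCOC)cc3O2)ccc1OCOC
F4 | step 7 | (3S)-3-[3-geranyl-4-(methoxymethoxy)phenyl]-N-methoxy-N-methyl-3-(triethylsilyloxy)propanamide | CC(C)=CCC/C(C)=C/Cc1cc([C@@H](O[Si](CC)(CC)CC)CC(=O)N(C)OC)ccc1OCOC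
F5 | step 7 | 6-{(6S)-6-[3-geranyl-4-(methoxymethoxy)phenyl]-2,4-dioxo-6-(triethylsilyloxy)hexyl}-2,2-dimethyl-4H-1,3-dioxin-4-one | CC(C)=CCC/C(C)=C/Cc1cc([C@@H](O[Si](CC)(CC)CC)CC(=O)CC(=O)CC2=CC(=O)OC(C)(C)O2)ccc1OCOC
F6 | step 4 | 3-geranyl-4-(methoxymethoxy)benzaldehyde | CC(C)=CCC/C(C)=C/Cc1cc(C=O)ccc1OCOC
F7 | step 4 | S-tert-butyl (3S)-3-[3-geranyl-4-(methoxymethoxy)phenyl]-3-hydroxypropanethioate | CC(C)=CCC/C(C)=C/Cc1cc([C@@H](O)CC(=O)SC(C)(C)C)ccc1OCOC
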